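**Retrosynthetic overview**
1. Target 14 ⇒ oleic acid 12 + bis-epoxide 11. The C3–CH bond and the benzylic stereocentre are made last, by an epoxide-to-ester 1,2-indolyl shift (inversion) that leaves the C6 oxirane alone.
2. 11 ⇒ N-Boc tetraol 8. Both oxiranes are closed in one pot (secondary mesylate, tertiary alkoxide, inversion) and the N-Boc group is lost in the same pot.
3. 8 ⇒ diiodoindole 6 + two molecules of epoxy alcohol 3. Both aryl–CH2 bonds are made in one blue-light nickel/photoredox cross-electrophile coupling.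
4. 3 ⇒ methyl (S)-glycidate 1, the only chiral material; its stereogenic carbon becomes both stereocentres of the target. 6 ⇒ 6-iodoindole 4.
5. Ring order: the indole is bought; the two oxiranes form together in step 4; a spirocyclopropane is a transient in step 5; no other ring is made.

Assumption: the target is taken exactly as the SMILES (benzylic carbon S, oxirane carbon R, 9Z olefin), and 1, 4 and 12 are catalogue chemicals.

**Step 1**
Reactants: 1 methyl (2S)-oxirane-2-carboxylate (methyl (S)-glycidate)
Product: 3 2-[(2S)-oxiran-2-yl]propan-2-ol, via epoxy ketone 2 (not isolated)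
Conditions: MeMgCl (2.2 equiv), THF, −78 to −40 °C; cold satd NH4Cl; careful distillation
Reagents that add atoms: methylmagnesium chloride, C[Mg]Cl
Why: Double Grignard addition to the ester through ketone 2; without copper or a Lewis acid MeMgCl does not open a terminal oxirane below −40 °C, chloride is a poor halohydrin former, and the stereocentre is neither enolised nor substituted, so (S) is carried over.

**Step 2**
Reactants: 4 6-iodo-1H-indole
Product: 6 tert-butyl 3,6-diiodo-1H-indole-1-carboxylate, via 3,6-diiodo-1H-indole 5 (not isolated)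
Conditions: NIS (1.05 equiv), DMF, 0 °C, dark; then Boc2O (1.5 equiv), DMAP (0.1 equiv), Et3N, rt
Reagents that add atoms: N-iodosuccinimide, O=C1CCC(=O)N1I; di-tert-butyl dicarbonate, CC(C)(C)OC(=O)OC(=O)OC(C)(C)C
Why: Electrophilic aromatic iodination at C3, the most nucleophilic indole position, then DMAP-catalysed N-acylation, which stabilises the light-sensitive 3-iodoindole and switches off C3 nucleophilicity until the end of step 4.

**Step 3**
Reactants: 6 tert-butyl 3,6-diiodo-1H-indole-1-carboxylate; 3 2-[(2S)-oxiran-2-yl]propan-2-ol (3 equiv)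
Product: 8 tert-butyl 3,6-bis[(2S)-2,3-dihydroxy-3-methylbutyl]-1H-indole-1-carboxylate, via iodohydrin 7 (not isolated)
Conditions: NiCl2(dme) (15 mol%), 4,4'-di-tert-butyl-2,2'-bipyridine (20 mol%), 4CzIPN (3 mol%), NaI (0.3 equiv), Et3N (6 equiv), DMA, 450 nm LEDs, 25 °C
Reagents that add atoms: none
Why: Linear-selective nickel/photoredox cross-electrophile coupling of aryl iodides with terminal aliphatic epoxides, in which iodide opens 3 at CH2 to iodohydrin 7, the photocatalyst/Et3N system turns its C–I bond into a primary β-hydroxyalkyl radical, and the arylnickel species at C3 and at C6 captures it and reductively eliminates; the carbinol carbon is never a radical or a leaving group, so its (S) configuration comes unchanged from 3.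

**Step 4**
Reactants: 8 tert-butyl 3,6-bis[(2S)-2,3-dihydroxy-3-methylbutyl]-1H-indole-1-carboxylate
Product: 11 3,6-bis{[(2R)-3,3-dimethyloxiran-2-yl]methyl}-1H-indole, via bis-mesylate 9 (not isolated), via N-Boc bis-epoxide 10 (not isolated)
Conditions: MsCl (2.3 equiv), Et3N (4 equiv), CH2Cl2, −20 °C; then NaOMe (8 equiv), MeOH, 0 °C to rt; basic alumina filtration, use at once
Reagents that add atoms: none
Why: Sulfene mesylation takes only the two secondary hydroxyls, methoxide then closes both oxiranes by intramolecular Williamson displacement with inversion ((S)-carbinol to (R)-oxirane carbon) while the electron-poor N-Boc indole cannot participate through C3, and the same NaOMe/MeOH removes the azole-type carbamate by methanolysis.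

**Step 5**
Reactants: 11 3,6-bis{[(2R)-3,3-dimethyloxiran-2-yl]methyl}-1H-indole; 12 oleic acid ((9Z)-octadec-9-enoic acid)
Product: 14 (2S)-2-(6-{[(2R)-3,3-dimethyloxiran-2-yl]methyl}-1H-indol-3-yl)-3-hydroxy-3-methylbutyl (9Z)-octadec-9-enoate, via spirocyclopropane indolenine 13 (not isolated)
Conditions: 12 (3 equiv), PhMe (0.05 M), 60 °C, Ar, dark; Et3N-washed silica
Reagents that add atoms: none
Why: Proposed new method: a carboxylic-acid-triggered, anchimerically assisted epoxide-to-ester 1,2-indolyl shift, in which hydrogen bonding of oleic acid to the C3-side oxirane lets the enamine-like indole C3 attack the secondary oxirane carbon from the back (3-exo-tet SN2, inversion) to give spiroindolenine 13, N-protonation makes this a cyclopropyl iminium, and oleate opens it at the unhindered CH2 with rearomatisation, so the indolyl group ends on the former oxirane CH as the (S) centre beside the free tertiary alcohol and the oleate sits on the former benzylic CH2; the C6 oxirane has no such neighbour (participation there would cost benzene aromaticity) and a weak acid in a non-ionising solvent should not open it at this temperature; the closest known reactions are the aryl-assisted solvolysis of tryptophyl sulfonates through spiro[cyclopropane-1,3'-indolenines] and phenonium-type 1,2-aryl shifts in epoxide openings.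

**Compound list**
1 | methyl (2S)-oxirane-2-carboxylate | COC(=O)[C@@H]1CO1 | starting material
2 | 1-[(2S)-oxiran-2-yl]ethan-1-one | CC(=O)[C@@H]1CO1 | intermediate (not isolated)
3 | 2-[(2S)-oxiran-2-yl]propan-2-ol | CC(C)(O)[C@@H]1CO1 | intermediate
4 | 6-iodo-1H-indole | Ic1ccc2cc[nH]c2c1 | starting material
5 | 3,6-diiodo-1H-indole | Ic1ccc2c(I)c[nH]c2c1 | intermediate (not isolated)
6 | tert-butyl 3,6-diiodo-1H-indole-1-carboxylate | CC(C)(C)OC(=O)n1cc(I)c2ccc(I)cc12 | intermediate
7 | (2R)-1-iodo-3-methylbutane-2,3-diol | CC(C)(O)[C@@H](O)CI | intermediate (not isolated)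
8 | tert-butyl 3,6-bis[(2S)-2,3-dihydroxy-3-methylbutyl]-1H-indole-1-carboxylate | CC(C)(C)OC(=O)n1cc(C[C@H](O)C(C)(C)O)c2ccc(C[C@H](O)C(C)(C)O)cc12 | intermediate
9 | tert-butyl 3,6-bis[(2S)-3-hydroxy-2-(methanesulfonyloxy)-3-methylbutyl]-1H-indole-1-carboxylate | CC(C)(C)OC(=O)n1cc(C[C@H](OS(C)(=O)=O)C(C)(C)O)c2ccc(C[C@H](OS(C)(=O)=O)C(C)(C)O)cc12 | intermediate (not isolated)
10 | tert-butyl 3,6-bis{[(2R)-3,3-dimethyloxiran-2-yl]methyl}-1H-indole-1-carboxylate | CC(C)(C)OC(=O)n1cc(C[C@H]2OC2(C)C)c2ccc(C[C@H]3OC3(C)C)cc12 | intermediate (not isolated)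
11 | 3,6-bis{[(2R)-3,3-dimethyloxiran-2-yl]methyl}-1H-indole | CC1(C)O[C@@H]1Cc1c[nH]c2cc(C[C@H]3OC3(C)C)ccc12 | intermediate
12 | oleic acid, (9Z)-octadec-9-enoic acid | CCCCCCCC/C=C\CCCCCCCC(=O)O | starting material
13 | (2R)-6'-{[(2R)-3,3-dimethyloxiran-2-yl]methyl}-2-(2-hydroxypropan-2-yl)spiro[cyclopropane-1,3'-indole], both epimers at the spiro carbon | CC(C)(O)[C@@H]1CC12C=Nc3cc(C[C@H]4OC4(C)C)ccc23 | intermediate (not isolated)
14 | (2S)-2-(6-{[(2R)-3,3-dimethyloxiran-2-yl]methyl}-1H-indol-3-yl)-3-hydroxy-3-methylbutyl (9Z)-octadec-9-enoate | CCCCCCCC/C=C\CCCCCCCC(=O)OC[C@H](c1c[nH]c2cc(C[C@H]3OC3(C)C)ccc12)C(C)(C)O | target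

**Count and risks**
Total step count: 5. Longest linear sequence: 4 steps (4 → 6 → 8 → 11 → 14, or 1 → 3 → 8 → 11 → 14). No separate protection or deprotection step: the Boc group goes on in the iodination pot and comes off in the epoxide-forming pot.

The three steps most likely to fail:

Step 5 (the proposed new step). Risks are acid opening at the tertiary oxirane carbon, cyclisation through C2, and slow loss of the C6 oxirane to oleic acid. The fallback sets out from 4 and returns at 14. It uses the known aryl-assisted solvolysis of a tryptophyl-type sulfonate, which involves one inversion instead of two and therefore needs the enantiomeric glycidate for the C3 side chain. Purchased methyl (R)-glycidate is treated as in step 1 and gives, through 1-[(2R)-oxiran-2-yl]ethan-1-one F6 formed in the flask, 2-[(2R)-oxiran-2-yl]propan-2-ol F7. The indol-1-ylmagnesium bromide of 4 (EtMgBr, CH2Cl2/Et2O, 0 °C to rt) opens the bromomagnesium alkoxide of F7 at CH2 through C3 and gives (2R)-1-(6-iodo-1H-indol-3-yl)-3-methylbutane-2,3-diol F8. MsCl/Et3N at −20 °C gives (2R)-3-hydroxy-1-(6-iodo-1H-indol-3-yl)-3-methylbutan-2-yl methanesulfonate F9. Heating F9 in MeCN at 60 °C with Cs2CO3 (0.6 equiv) and 12 (3 equiv) lets C3 displace the mesylate with inversion to (2R)-2-(2-hydroxypropan-2-yl)-6'-iodospiro[cyclopropane-1,3'-indole] F10, which oleate opens at CH2 to (2S)-3-hydroxy-2-(6-iodo-1H-indol-3-yl)-3-methylbutyl (9Z)-octadec-9-enoate F11. The C6 iodide of F11 is coupled with 3 under the step 3 conditions (through 7) to (2S)-2-{6-[(2S)-2,3-dihydroxy-3-methylbutyl]-1H-indol-3-yl}-3-hydroxy-3-methylbutyl (9Z)-octadec-9-enoate F12. Cyclodehydration with PPh3/DIAD (secondary oxyphosphonium displaced by the tertiary hydroxyl, inversion) closes the (R)-oxirane and gives 14.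

Step 3 (double photochemical coupling). Risks are an incomplete second coupling, hydrodeiodination, and the tertiary alcohol interfering with the epoxide opening. The fallback sets out from 3 and 6 and returns at 8. Epoxide 3 is opened with LiI/AcOH in THF to iodohydrin 7, now isolated, and protected with 2,2-dimethoxypropane/PPTS as (4R)-4-(iodomethyl)-2,2,5,5-tetramethyl-1,3-dioxolane F4. This preformed alkyl iodide is joined to both C–I bonds of 6 without light in a thermal reductive cross-electrophile coupling (NiI2, 4,4'-di-tert-butyl-2,2'-bipyridine, pyridine, Mn powder, DMPU, 60 °C) to give tert-butyl 3,6-bis{[(4S)-2,2,5,5-tetramethyl-1,3-dioxolan-4-yl]methyl}-1H-indole-1-carboxylate F5. AcOH/H2O/THF at 45 °C removes both acetonides and gives 8.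

Step 1 (Grignard addition beside an oxirane). Risks are halohydrin formation, Payne rearrangement on work-up, and loss of the small, volatile, water-soluble 3. The fallback sets out from 1 and 6 and returns at 8; it reverses the order so that the oxirane never meets a Grignard reagent. Ester 1 itself is the epoxide partner in the step 3 coupling with 6. Iodide opens it at C3 to methyl (2R)-2-hydroxy-3-iodopropanoate F1 in the flask, and the coupling gives tert-butyl 3,6-bis[(2S)-2-hydroxy-3-methoxy-3-oxopropyl]-1H-indole-1-carboxylate F2. MeMgCl (9 equiv, THF, −40 to −10 °C, where the N-Boc group of an indole should survive) then adds through tert-butyl 3,6-bis[(2S)-2-hydroxy-3-oxobutyl]-1H-indole-1-carboxylate F3 to give 8.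

**Further compounds**
F1 | step 1 | methyl (2R)-2-hydroxy-3-iodopropanoate | COC(=O)[C@@H](O)CI
F2 | step 1 | tert-butyl 3,6-bis[(2S)-2-hydroxy-3-methoxy-3-oxopropyl]-1H-indole-1-carboxylate | COC(=O)[C@@H](O)Cc1cn(C(=O)OC(C)(C)C)c2cc(C[C@H](O)C(=O)OC)ccc12
F3 | step 1 | tert-butyl 3,6-bis[(2S)-2-hydroxy-3-oxobutyl]-1H-indole-1-carboxylate | CC(=O)[C@@H](O)Cc1cn(C(=O)OC(C)(C)C)c2cc(C[C@H](O)C(C)=O)ccc12
F4 | step 3 | (4R)-4-(iodomethyl)-2,2,5,5-tetramethyl-1,3-dioxolane | CC1(C)OC(C)(C)O[C@H]1CI
F5 | step 3 | tert-butyl 3,6-bis{[(4S)-2,2,5,5-tetramethyl-1,3-dioxolan-4-yl]methyl}-1H-indole-1-carboxylate | CC(C)(C)OC(=O)n1cc(C[C@@H]2OC(C)(C)OC2(C)C)c2ccc(C[C@@H]3OC(C)(C)OC3(C)C)cc12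
F6 | step 5 | 1-[(2R)-oxiran-2-yl]ethan-1-one | CC(=O)[C@H]1CO1
F7 | step 5 | 2-[(2R)-oxiran-2-yl]propan-2-ol | CC(C)(O)[C@H]1CO1
F8 | step 5 | (2R)-1-(6-iodo-1H-indol-3-yl)-3-methylbutane-2,3-diol | CC(C)(O)[C@H](O)Cc1c[nH]c2cc(I)ccc12
F9 | step 5 | (2R)-3-hydroxy-1-(6-iodo-1H-indol-3-yl)-3-methylbutan-2-yl methanesulfonate | CC(C)(O)[C@H](OS(C)(=O)=O)Cc1c[nH]c2cc(I)ccc12
F10 | step 5 | (2R)-2-(2-hydroxypropan-2-yl)-6'-iodospiro[cyclopropane-1,3'-indole], both epimers at the spiro carbon | CC(C)(O)[C@@H]1CC12C=Nc3cc(I)ccc23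
F11 | step 5 | (2S)-3-hydroxy-2-(6-iodo-1H-indol-3-yl)-3-methylbutyl (9Z)-octadec-9-enoate | CCCCCCCC/C=C\CCCCCCCC(=O)OC[C@H](c1c[nH]c2cc(I)ccc12)C(C)(C)O
F12 | step 5 | (2S)-2-{6-[(2S)-2,3-dihydroxy-3-methylbutyl]-1H-indol-3-yl}-3-hydroxy-3-methylbutyl (9Z)-octadec-9-enoate | CCCCCCCC/C=C\CCCCCCCC(=O)OC[C@H](c1c[nH]c2cc(C[C@H](O)C(C)(C)O)ccc12)C(C)(C)O
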